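At early times the protic impurity reacts with starting material, and two chemists then disagree about what the flask does next.

    starting material + protic impurity → quenched substrate (k1 = 0.0542 M⁻¹ s⁻¹)
    starting material + acid → weak acid + acid + target (k2 = 0.00175 M⁻¹ s⁻¹)
    weak acid ⇌ conjugate base + acid, settled at all times (K3 = 1.6 × 10⁻⁵ M)
    starting material → weak acid + target (k4 = 1.79 × 10⁻⁶ s⁻¹)
    target ⇌ isomer of the product (K5 = 0.15, k5 = 9.93 × 10⁻⁷ s⁻¹)

starting material 0.13 M; acid 0.0130 M; protic impurity 2.60 mM; time 20 h

- acid is the free proton; pH is minus the decimal logarithm of its molar concentration
- run time (flask): 20 h

1. part of the starting material that has reacted at 20 h
2. pH of the solution at 20 h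

The first chemist says that acid leaves the catalysed step as it entered, so [acid] stays at its charge and the starting material decays pseudo-first-order. The time constant of that decay, one over the sum of the catalysed rate constant times [acid] and the uncatalysed rate constant, is 11.3 h. The protic impurity runs down with a time constant of about 2.37 min, much shorter than that, so it enters as a correction: it removes 2.00% of the starting material at the outset. The first view then gives 83.3% reacted at 20 h.

The second chemist says the clock speeds up. Weak acid builds towards 0.127 M, and dissociating by itself that gives 1.43 mM of proton, 11.0% of the charged acid. Added to the charged acid and held over the whole run, this gives 86.0% reacted.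

I compute the correction differently. With the charged acid already present, the balance gives extra proton equal to the dissociation constant times [weak acid] over [acid]. At its fullest that is 0.157 mM, far below the second chemist's figure. It is 1.21% of the charge and lowers the pH by 0.00521, so I commit to 83.3%.

The forecast takes the first chemist's side with a slightly different number, 83.5% against my 83.3%, and gives pH 1.88, saying the “weak acid formed barely dissociates”.

The simulation gives 83.4% and pH 1.88, with acid at 101% of its charge. The same time constant puts 40.5% of the starting material in the flask at 10.0 h, and the run shows 40.4%. For the neighbour flask charged with 0.0032 M of acid, holding [acid] at that charge makes the time constant 37.6 h, which gives 42.4% reacted, and the run shows 43.4%. The second chemist's concern has its region in this thinly charged neighbour flask, where acid stands further above its charge than in the first flask: it reads 108% of its charge at 20.0 h, and conjugate base reads 2.49 × 10⁻⁴ M.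

The constants used here belong to no real substance; the result is computed.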